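**Retrosynthetic overview**

1. Target 23 comes from pentabenzyl ether 22 by hydrogenolysis, and 22 from tetraketone 20 by aldol closure of ring B. The strategy rests on ring B, the 2,4-dihydroxy-6-methylbenzoyl ring on ring A, being a folded 3,5,7-triketo chain on the benzophenone carbonyl; its bond between the carbonyl-bearing and the methyl-bearing carbon (chain C2–C7) is made last.
2. Tetraketone 20 comes from Claisen acylation of the trianion of heptane-2,4,6-trione 18 (from 2,6-dimethyl-4H-pyran-4-one 16) by the ring A methyl ester 15.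
3. Ester 15 comes from the symmetric bis-ester 6: on one ester the ring B' chain is built in two bites (pentane-2,4-dione dianion, then terminal acetylation of the triketone trianion) and closed by the same aldol; 4-O-benzylation and 2-O-methylation then set ring B' apart from ring B.
4. Bis-ester 6 is the benzylated methylene-bridged dimer 5, made from two molecules of methyl 2,6-dihydroxy-4-methoxybenzoate 2 and formaldehyde 3; 2 comes from methyl 2,4,6-trihydroxybenzoate 1.
5. Ring order: rings A and A' are bought and bridged (step 2), ring B' is closed in step 6, ring B in step 11.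

Key step: step 11

Assumption: ring A carries ring B and ring A' carries ring B'; each polyketone chain is numbered from C1 (aryl ketone) to its terminal methyl; the polyketones 9, 11, 18 and 20 are taken on without storage because acid recloses them to 4-pyranones.

**Step 1**
Reactants: 1 methyl 2,4,6-trihydroxybenzoate
Product: 2 methyl 2,6-dihydroxy-4-methoxybenzoate
Conditions: Me2SO4 (1.0 equiv), K2CO3 (1.0 equiv), acetone, 25 °C
Reagents that add atoms: dimethyl sulfate, COS(=O)(=O)OC
Why: Williamson O-methylation; the 4-hydroxyl is the most acidic one and the only one not hydrogen-bonded to the ester, so one equivalent of a hard methylating agent should stop at the 4-methyl ether.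

**Step 2**
Reactants: 2 methyl 2,6-dihydroxy-4-methoxybenzoate (two molecules enter the product); 3 formaldehyde
Product: 5 dimethyl 3,3'-methylenebis(2,6-dihydroxy-4-methoxybenzoate), via benzylic alcohol 4 (not isolated)
Conditions: 37% aq. HCHO (0.4 equiv per 2), cat. HCl, MeOH–H2O, 40 °C
Reagents that add atoms: second molecule of methyl 2,6-dihydroxy-4-methoxybenzoate (2), COC(=O)c1c(O)cc(OC)cc1O
Why: Acid-catalysed hydroxymethylation of 2 at C3 gives benzylic alcohol 4, whose protonated form alkylates a second molecule of 2 with loss of water in a Friedel–Crafts reaction (novolac-type phenol–formaldehyde condensation); C3 and C5 of 2 are equivalent, so only one diarylmethane can form, and the deficit of formaldehyde holds back oligomers while excess 2 is recovered.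

**Step 3**
Reactants: 5 dimethyl 3,3'-methylenebis(2,6-dihydroxy-4-methoxybenzoate)
Product: 6 dimethyl 3,3'-methylenebis[2,6-bis(benzyloxy)-4-methoxybenzoate]
Conditions: BnBr (6 equiv), K2CO3 (8 equiv), cat. Bu4NI, DMF, 60 °C
Reagents that add atoms: benzyl bromide, BrCc1ccccc1
Why: Fourfold Williamson etherification; carbonate in DMF favours O- over C-benzylation, and warming with iodide catalysis should overcome the hydrogen bonding of the hydroxyls to the esters.

**Step 4**
Reactants: 7 pentane-2,4-dione; 6 dimethyl 3,3'-methylenebis[2,6-bis(benzyloxy)-4-methoxybenzoate]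
Product: 9 methyl 2,6-bis(benzyloxy)-3-{[2,4-bis(benzyloxy)-3-(3,5-dioxohexanoyl)-6-methoxyphenyl]methyl}-4-methoxybenzoate, via dilithium dienolate 8 (not isolated)
Conditions: 7 (1.2 equiv), LiN(i-Pr)2 (2.4 equiv), THF, 0 °C; then 6 (1.0 equiv), 0 °C to 25 °C; then 1 M HCl, 0 °C
Reagents that add atoms: none
Why: Hauser–Harris Claisen acylation of a β-diketone dianion by an aromatic ester: the terminal carbanion of 8 attacks one ester and a second equivalent of 8 deprotonates the new C2 methylene, so the limiting amount of this stable, exactly dosable dianion and the doubly charged mono-adduct should hold the reaction at mono-acylation, and neutral unreacted 6 is separated from acidic 9 and recycled.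

**Step 5**
Reactants: 9 methyl 2,6-bis(benzyloxy)-3-{[2,4-bis(benzyloxy)-3-(3,5-dioxohexanoyl)-6-methoxyphenyl]methyl}-4-methoxybenzoate
Product: 11 methyl 2,6-bis(benzyloxy)-3-{[2,4-bis(benzyloxy)-6-methoxy-3-(3,5,7-trioxooctanoyl)phenyl]methyl}-4-methoxybenzoate, via triketone trienolate 10 (not isolated)
Conditions: LiN(i-Pr)2 (3.1 equiv), THF, −20 °C; then MeC(O)N(OMe)Me (1.5 equiv), −20 °C to 0 °C; then 1 M HCl, 0 °C
Reagents that add atoms: N-methoxy-N-methylacetamide, CC(=O)N(C)OC
Why: Terminal C-acylation of a 1,3,5-triketone trianion (Hauser–Harris chain extension, run as a Weinreb ketone synthesis): the terminal methyl carbanion of 10 is the last formed and most nucleophilic site, the amide gives a chelated tetrahedral adduct that releases the ketone only on acid work-up, and the di-ortho-substituted methyl ester should not compete with the amide at −20 °C.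

**Step 6**
Reactants: 11 methyl 2,6-bis(benzyloxy)-3-{[2,4-bis(benzyloxy)-6-methoxy-3-(3,5,7-trioxooctanoyl)phenyl]methyl}-4-methoxybenzoate
Product: 13 methyl 2,6-bis(benzyloxy)-3-{[2,4-bis(benzyloxy)-3-(2,4-dihydroxy-6-methylbenzoyl)-6-methoxyphenyl]methyl}-4-methoxybenzoate, via aldol carbinol 12 (not isolated)
Conditions: aq. KHCO3–K2CO3 buffer (pH 9.5), THF–MeOH, N2, 25 °C
Reagents that add atoms: none
Why: Intramolecular aldol condensation of the C2 enolate onto the C7 methyl ketone (6-(enolexo)-exo-trig), then dehydration and enolization to the resorcinol of ring B'; the aryl ketone is screened by two ortho benzyloxy groups and the hindered methyl ester on the other ring should not hydrolyse at this pH.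

**Step 7**
Reactants: 13 methyl 2,6-bis(benzyloxy)-3-{[2,4-bis(benzyloxy)-3-(2,4-dihydroxy-6-methylbenzoyl)-6-methoxyphenyl]methyl}-4-methoxybenzoate
Product: 14 methyl 2,6-bis(benzyloxy)-3-({2,4-bis(benzyloxy)-3-[4-(benzyloxy)-2-hydroxy-6-methylbenzoyl]-6-methoxyphenyl}methyl)-4-methoxybenzoate
Conditions: BnBr (1.05 equiv), K2CO3 (1.1 equiv), acetone, 40 °C
Reagents that add atoms: benzyl bromide, BrCc1ccccc1
Why: Williamson etherification; in a 2,4-dihydroxybenzophenone the 4-hydroxyl is more acidic and unchelated while the 2-hydroxyl is locked in a hydrogen bond to the ketone, so one equivalent should benzylate only the 4-position.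

**Step 8**
Reactants: 14 methyl 2,6-bis(benzyloxy)-3-({2,4-bis(benzyloxy)-3-[4-(benzyloxy)-2-hydroxy-6-methylbenzoyl]-6-methoxyphenyl}methyl)-4-methoxybenzoate
Product: 15 methyl 2,6-bis(benzyloxy)-3-({2,4-bis(benzyloxy)-3-[4-(benzyloxy)-2-methoxy-6-methylbenzoyl]-6-methoxyphenyl}methyl)-4-methoxybenzoate
Conditions: MeI (5 equiv), K2CO3 (3 equiv), DMF, 50 °C
Reagents that add atoms: iodomethane, CI
Why: Williamson O-methylation of the remaining chelated phenol under forcing but mild conditions; no free phenol is left on ring A', so no xanthone can form by displacement.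

**Step 9**
Reactants: 16 2,6-dimethyl-4H-pyran-4-one
Product: 18 heptane-2,4,6-trione, via barium dienolate 17 (not isolated)
Conditions: Ba(OH)2·8H2O (1.1 equiv), H2O, 60 °C; then 2 M HCl, Et2O, 0 °C; used at once
Reagents that add atoms: water, O
Why: Hydroxide adds in conjugate fashion to C2 of the 4-pyranone and the hemiketal opens by retro-oxa-Michael reaction; the triketone is held as its barium salt and freed by cold acid before it can reclose.

**Step 10**
Reactants: 18 heptane-2,4,6-trione; 15 methyl 2,6-bis(benzyloxy)-3-({2,4-bis(benzyloxy)-3-[4-(benzyloxy)-2-methoxy-6-methylbenzoyl]-6-methoxyphenyl}methyl)-4-methoxybenzoate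
Product: 20 1-[2,6-bis(benzyloxy)-3-({2,4-bis(benzyloxy)-3-[4-(benzyloxy)-2-methoxy-6-methylbenzoyl]-6-methoxyphenyl}methyl)-4-methoxyphenyl]octane-1,3,5,7-tetraone, via heptanetrione trienolate 19 (not isolated)
Conditions: 18 (4 equiv), LiN(i-Pr)2 (12 equiv), THF, 0 °C; then 15 (1 equiv), 0 °C to 25 °C; then 1 M HCl, 0 °C
Reagents that add atoms: none
Why: Claisen condensation of a polyketone trianion with an aromatic ester (Hauser–Harris acylation): the terminal carbanion of 19 attacks the ester and further 19 deprotonates the new C2 methylene, so an excess is used to drive the single ester to completion; the ring A'–ring B' ketone carries four ortho substituents and no α-hydrogen, so it should neither add the nucleophile nor enolize.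

**Step 11**
Reactants: 20 1-[2,6-bis(benzyloxy)-3-({2,4-bis(benzyloxy)-3-[4-(benzyloxy)-2-methoxy-6-methylbenzoyl]-6-methoxyphenyl}methyl)-4-methoxyphenyl]octane-1,3,5,7-tetraone
Product: 22 [2,6-bis(benzyloxy)-3-({2,4-bis(benzyloxy)-3-[4-(benzyloxy)-2-methoxy-6-methylbenzoyl]-6-methoxyphenyl}methyl)-4-methoxyphenyl](2,4-dihydroxy-6-methylphenyl)methanone, via aldol carbinol 21 (not isolated)
Conditions: aq. KHCO3–K2CO3 buffer (pH 9.5), THF–MeOH, N2, 25 °C
Reagents that add atoms: none
Why: At pH 9.5 the chain of 20 is enolized at its three doubly activated methylenes; the C2 enolate, flanked by the aryl ketone C1 and the C3 ketone, adds to the unhindered C7 methyl ketone to give carbinol 21, which loses water by E1cB elimination and tautomerizes twice to the resorcinol of ring B. The closest known reaction type is the biomimetic aldol cyclization of 1-aryl-octane-1,3,5,7-tetraones to 2,4-dihydroxy-6-methylbenzophenones. Ring B closes in a 6-(enolexo)-exo-trig mode, joining the carbon that bears the benzophenone carbonyl to the carbon that bears the methyl group. The two stereocentres of 21 are transient and vanish on aromatization, so none has to be controlled. The step needs C2-to-C7 rather than C6-to-C1 aldol selectivity and no heterocycle formation: C1 is an aryl ketone screened by the two ortho benzyloxy groups of ring A, C4 could only form a four-membered ring, the terminal methyl is not enolized at this pH, ring A has no free phenol that could close a chromone, and the absence of acid suppresses dehydrative closure to a 4-pyranone. Ring B should emerge with both hydroxyls free, as the target requires, while the five benzyl ethers, the methyl ethers and the ring A'–ring B' ketone are inert to the buffer.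

**Step 12**
Reactants: 22 [2,6-bis(benzyloxy)-3-({2,4-bis(benzyloxy)-3-[4-(benzyloxy)-2-methoxy-6-methylbenzoyl]-6-methoxyphenyl}methyl)-4-methoxyphenyl](2,4-dihydroxy-6-methylphenyl)methanone
Product: 23 [3-({3-(2,4-dihydroxy-6-methylbenzoyl)-2,4-dihydroxy-6-methoxyphenyl}methyl)-2,6-dihydroxy-4-methoxyphenyl](4-hydroxy-2-methoxy-6-methylphenyl)methanone
Conditions: H2 (1 atm), 10% Pd/C, EtOAc–MeOH, 25 °C
Reagents that add atoms: none
Why: Catalytic hydrogenolysis of the five benzyl aryl ethers; the aryl methyl ethers, the diarylmethane bridge and the two hindered, hydrogen-bonded diaryl ketones should survive neutral conditions at one atmosphere if the reaction is stopped after uptake ceases.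

**Compound list**

1 | methyl 2,4,6-trihydroxybenzoate | COC(=O)c1c(O)cc(O)cc1O | starting material
2 | methyl 2,6-dihydroxy-4-methoxybenzoate | COC(=O)c1c(O)cc(OC)cc1O | intermediate
3 | formaldehyde | C=O | starting material
4 | methyl 2,6-dihydroxy-3-(hydroxymethyl)-4-methoxybenzoate (not isolated) | COC(=O)c1c(O)cc(OC)c(CO)c1O | intermediate
5 | dimethyl 3,3'-methylenebis(2,6-dihydroxy-4-methoxybenzoate) | COc1cc(O)c(C(=O)OC)c(O)c1Cc1c(OC)cc(O)c(C(=O)OC)c1O | intermediate
6 | dimethyl 3,3'-methylenebis[2,6-bis(benzyloxy)-4-methoxybenzoate] | COc1cc(OCc2ccccc2)c(C(=O)OC)c(OCc2ccccc2)c1Cc1c(OC)cc(OCc2ccccc2)c(C(=O)OC)c1OCc1ccccc1 | intermediate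
7 | pentane-2,4-dione | CC(=O)CC(C)=O | starting material
8 | dilithium dienolate of pentane-2,4-dione (not isolated) | [Li+].[Li+].C=C([O-])C=C(C)[O-] | intermediate
9 | methyl 2,6-bis(benzyloxy)-3-{[2,4-bis(benzyloxy)-3-(3,5-dioxohexanoyl)-6-methoxyphenyl]methyl}-4-methoxybenzoate | COc1cc(OCc2ccccc2)c(C(=O)OC)c(OCc2ccccc2)c1Cc1c(OC)cc(OCc2ccccc2)c(C(=O)CC(=O)CC(C)=O)c1OCc1ccccc1 | intermediate
10 | trilithium trienolate of triketone 9 (not isolated) | [Li+].[Li+].[Li+].COc1cc(OCc2ccccc2)c(C(=O)OC)c(OCc2ccccc2)c1Cc1c(OC)cc(OCc2ccccc2)c(C([O-])=CC([O-])=CC(=C)[O-])c1OCc1ccccc1 | intermediate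
11 | methyl 2,6-bis(benzyloxy)-3-{[2,4-bis(benzyloxy)-6-methoxy-3-(3,5,7-trioxooctanoyl)phenyl]methyl}-4-methoxybenzoate | COc1cc(OCc2ccccc2)c(C(=O)OC)c(OCc2ccccc2)c1Cc1c(OC)cc(OCc2ccccc2)c(C(=O)CC(=O)CC(=O)CC(C)=O)c1OCc1ccccc1 | intermediate
12 | methyl 2,6-bis(benzyloxy)-3-{[2,4-bis(benzyloxy)-3-(2-hydroxy-2-methyl-4,6-dioxocyclohexane-1-carbonyl)-6-methoxyphenyl]methyl}-4-methoxybenzoate (not isolated; transient mixture of stereoisomers) | COc1cc(OCc2ccccc2)c(C(=O)OC)c(OCc2ccccc2)c1Cc1c(OC)cc(OCc2ccccc2)c(C(=O)C2C(=O)CC(=O)CC2(C)O)c1OCc1ccccc1 | intermediate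
13 | methyl 2,6-bis(benzyloxy)-3-{[2,4-bis(benzyloxy)-3-(2,4-dihydroxy-6-methylbenzoyl)-6-methoxyphenyl]methyl}-4-methoxybenzoate | COc1cc(OCc2ccccc2)c(C(=O)OC)c(OCc2ccccc2)c1Cc1c(OC)cc(OCc2ccccc2)c(C(=O)c2c(C)cc(O)cc2O)c1OCc1ccccc1 | intermediate
14 | methyl 2,6-bis(benzyloxy)-3-({2,4-bis(benzyloxy)-3-[4-(benzyloxy)-2-hydroxy-6-methylbenzoyl]-6-methoxyphenyl}methyl)-4-methoxybenzoate | COc1cc(OCc2ccccc2)c(C(=O)OC)c(OCc2ccccc2)c1Cc1c(OC)cc(OCc2ccccc2)c(C(=O)c2c(C)cc(OCc3ccccc3)cc2O)c1OCc1ccccc1 | intermediate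
15 | methyl 2,6-bis(benzyloxy)-3-({2,4-bis(benzyloxy)-3-[4-(benzyloxy)-2-methoxy-6-methylbenzoyl]-6-methoxyphenyl}methyl)-4-methoxybenzoate | COc1cc(OCc2ccccc2)c(C(=O)OC)c(OCc2ccccc2)c1Cc1c(OC)cc(OCc2ccccc2)c(C(=O)c2c(C)cc(OCc3ccccc3)cc2OC)c1OCc1ccccc1 | intermediate
16 | 2,6-dimethyl-4H-pyran-4-one | CC1=CC(=O)C=C(C)O1 | starting material
17 | barium dienolate of heptane-2,4,6-trione (not isolated) | [Ba+2].CC(=O)C=C([O-])C=C(C)[O-] | intermediate
18 | heptane-2,4,6-trione | CC(=O)CC(=O)CC(C)=O | intermediate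
19 | trilithium trienolate of heptane-2,4,6-trione (not isolated) | [Li+].[Li+].[Li+].C=C([O-])C=C([O-])C=C(C)[O-] | intermediate
20 | 1-[2,6-bis(benzyloxy)-3-({2,4-bis(benzyloxy)-3-[4-(benzyloxy)-2-methoxy-6-methylbenzoyl]-6-methoxyphenyl}methyl)-4-methoxyphenyl]octane-1,3,5,7-tetraone | COc1cc(OCc2ccccc2)c(C(=O)CC(=O)CC(=O)CC(C)=O)c(OCc2ccccc2)c1Cc1c(OC)cc(OCc2ccccc2)c(C(=O)c2c(C)cc(OCc3ccccc3)cc2OC)c1OCc1ccccc1 | intermediate
21 | [2,6-bis(benzyloxy)-3-({2,4-bis(benzyloxy)-3-[4-(benzyloxy)-2-methoxy-6-methylbenzoyl]-6-methoxyphenyl}methyl)-4-methoxyphenyl](2-hydroxy-2-methyl-4,6-dioxocyclohexyl)methanone (not isolated; transient mixture of stereoisomers) | COc1cc(OCc2ccccc2)c(C(=O)C2C(=O)CC(=O)CC2(C)O)c(OCc2ccccc2)c1Cc1c(OC)cc(OCc2ccccc2)c(C(=O)c2c(C)cc(OCc3ccccc3)cc2OC)c1OCc1ccccc1 | intermediate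
22 | [2,6-bis(benzyloxy)-3-({2,4-bis(benzyloxy)-3-[4-(benzyloxy)-2-methoxy-6-methylbenzoyl]-6-methoxyphenyl}methyl)-4-methoxyphenyl](2,4-dihydroxy-6-methylphenyl)methanone | COc1cc(OCc2ccccc2)c(C(=O)c2c(C)cc(O)cc2O)c(OCc2ccccc2)c1Cc1c(OC)cc(OCc2ccccc2)c(C(=O)c2c(C)cc(OCc3ccccc3)cc2OC)c1OCc1ccccc1 | intermediate
23 | [3-({3-(2,4-dihydroxy-6-methylbenzoyl)-2,4-dihydroxy-6-methoxyphenyl}methyl)-2,6-dihydroxy-4-methoxyphenyl](4-hydroxy-2-methoxy-6-methylphenyl)methanone | COc1cc(O)c(C(=O)c2c(C)cc(O)cc2O)c(O)c1Cc1c(OC)cc(O)c(C(=O)c2c(C)cc(O)cc2OC)c1O | target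

**Step count and risks**

Total step count: 12. Longest linear sequence: 11 steps (steps 1, 2, 3, 4, 5, 6, 7, 8, 10, 11, 12); step 9 is a one-step side branch.

The three steps most likely to fail:

1. Step 4. Acyl transfer from the doubly ortho-benzyloxylated ester may be slow, and the acylation may run on at both esters of the symmetric substrate. The fallback sets out from 6 and returns at 13, replacing the two polyanion steps by a masked tetraketone. Bis-ester 6 would be half-saponified (KOH, 1 equiv, DMSO–H2O, 90 °C) to the mono-acid 2,6-bis(benzyloxy)-3-{[2,4-bis(benzyloxy)-6-methoxy-3-(methoxycarbonyl)phenyl]methyl}-4-methoxybenzoic acid F1, which is separated from neutral 6 by base extraction. Carbonyldiimidazole in THF would turn it into the acyl imidazolide F2. 2,6-Dimethyl-4H-pyran-4-one 16 would be deprotonated at one methyl group (LiN(SiMe3)2, 2 equiv, THF, −78 °C) to 2-(lithiomethyl)-6-methyl-4H-pyran-4-one F3. F2 would C-acylate this lateral carbanion to give the 2-aroylmethyl-6-methyl-4-pyranone F4. Aqueous Ba(OH)2 in THF–MeOH would then open the pyranone to 11, which should close in the same basic medium through 12 to 13.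

2. Step 10. Slow acyl transfer from the hindered ester consumes an advanced intermediate while the fragile trianion decays by self-condensation. The fallback sets out from 15 and returns at 20, building the chain in two bites as on ring A'. Ester 15 would be treated with a large excess of dilithium dienolate 8, made from pentane-2,4-dione 7 as in step 4 (LiN(i-Pr)2, THF, 0 °C to 25 °C), to give the 1-aryl-hexane-1,3,5-trione F5. Threefold deprotonation of F5 (LiN(i-Pr)2, 3.0 equiv, THF, −20 °C) would give its trilithium trienolate F6; the ring B' methyl group should stay untouched because its tetra-ortho-substituted ketone is twisted out of conjugation. Terminal C-acetylation of F6 with N-methoxy-N-methylacetamide as in step 5 would give 20.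

3. Step 11. Hydroxide may cleave the polyketone chain by retro-Claisen fragmentation, or the chain may close by dehydration to a 4-pyranone during handling, before the aldol takes place. The fallback sets out from 15 and returns at 23, replacing ring construction by a Friedel–Crafts union with a preformed ring B. Ester 15 would be saponified (KOH, DMSO–H2O, 100 °C) to the benzoic acid F7. Commercial orcinol would be benzylated (BnBr, K2CO3, DMF) to 3,5-bis(benzyloxy)toluene F8. Acylation of F8 by F7 promoted by (CF3CO)2O in CH2Cl2 (0 °C to 25 °C) should occur para to one benzyloxy group and ortho to the methyl group, giving the heptabenzyl ether F9. Hydrogenolysis of F9 under the conditions of step 12 would give 23.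

**Further compounds**

F1 | step 4 | 2,6-bis(benzyloxy)-3-{[2,4-bis(benzyloxy)-6-methoxy-3-(methoxycarbonyl)phenyl]methyl}-4-methoxybenzoic acid | COc1cc(OCc2ccccc2)c(C(=O)OC)c(OCc2ccccc2)c1Cc1c(OC)cc(OCc2ccccc2)c(C(=O)O)c1OCc1ccccc1
F2 | step 4 | methyl 2,6-bis(benzyloxy)-3-{[2,4-bis(benzyloxy)-3-(1H-imidazole-1-carbonyl)-6-methoxyphenyl]methyl}-4-methoxybenzoate | COc1cc(OCc2ccccc2)c(C(=O)OC)c(OCc2ccccc2)c1Cc1c(OC)cc(OCc2ccccc2)c(C(=O)n2ccnc2)c1OCc1ccccc1
F3 | step 4 | 2-(lithiomethyl)-6-methyl-4H-pyran-4-one | [Li+].[CH2-]C1=CC(=O)C=C(C)O1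
F4 | step 4 | methyl 2,6-bis(benzyloxy)-3-({2,4-bis(benzyloxy)-6-methoxy-3-[2-(6-methyl-4-oxo-4H-pyran-2-yl)acetyl]phenyl}methyl)-4-methoxybenzoate | COc1cc(OCc2ccccc2)c(C(=O)OC)c(OCc2ccccc2)c1Cc1c(OC)cc(OCc2ccccc2)c(C(=O)CC2=CC(=O)C=C(C)O2)c1OCc1ccccc1
F5 | step 10 | 1-[2,6-bis(benzyloxy)-3-({2,4-bis(benzyloxy)-3-[4-(benzyloxy)-2-methoxy-6-methylbenzoyl]-6-methoxyphenyl}methyl)-4-methoxyphenyl]hexane-1,3,5-trione | COc1cc(OCc2ccccc2)c(C(=O)CC(=O)CC(C)=O)c(OCc2ccccc2)c1Cc1c(OC)cc(OCc2ccccc2)c(C(=O)c2c(C)cc(OCc3ccccc3)cc2OC)c1OCc1ccccc1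
F6 | step 10 | trilithium trienolate of 1-[2,6-bis(benzyloxy)-3-({2,4-bis(benzyloxy)-3-[4-(benzyloxy)-2-methoxy-6-methylbenzoyl]-6-methoxyphenyl}methyl)-4-methoxyphenyl]hexane-1,3,5-trione | [Li+].[Li+].[Li+].COc1cc(OCc2ccccc2)c(C([O-])=CC([O-])=CC(=C)[O-])c(OCc2ccccc2)c1Cc1c(OC)cc(OCc2ccccc2)c(C(=O)c2c(C)cc(OCc3ccccc3)cc2OC)c1OCc1ccccc1
F7 | step 11 | 2,6-bis(benzyloxy)-3-({2,4-bis(benzyloxy)-3-[4-(benzyloxy)-2-methoxy-6-methylbenzoyl]-6-methoxyphenyl}methyl)-4-methoxybenzoic acid | COc1cc(OCc2ccccc2)c(C(=O)O)c(OCc2ccccc2)c1Cc1c(OC)cc(OCc2ccccc2)c(C(=O)c2c(C)cc(OCc3ccccc3)cc2OC)c1OCc1ccccc1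
F8 | step 11 | 3,5-bis(benzyloxy)toluene | Cc1cc(OCc2ccccc2)cc(OCc2ccccc2)c1
F9 | step 11 | [2,6-bis(benzyloxy)-3-({2,4-bis(benzyloxy)-3-[4-(benzyloxy)-2-methoxy-6-methylbenzoyl]-6-methoxyphenyl}methyl)-4-methoxyphenyl][2,4-bis(benzyloxy)-6-methylphenyl]methanone | COc1cc(OCc2ccccc2)c(C(=O)c2c(C)cc(OCc3ccccc3)cc2OCc2ccccc2)c(OCc2ccccc2)c1Cc1c(OC)cc(OCc2ccccc2)c(C(=O)c2c(C)cc(OCc3ccccc3)cc2OC)c1OCc1ccccc1
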